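The target is cut at the two identical diarylmethane bonds that join C5 of each inner ring D (the carbon para to the ring D oxygen) to the benzylic CH2 of an outer 2-hydroxybenzyl ring E. One nickel-electrocatalysed decarboxylative coupling forms both aryl–CH2 bonds at once, with the sites dictated solely by two pre-installed bromines, so no ortho/para ambiguity of phenol benzylation arises. The precursor is (2S)-pinostrobin carrying 5-bromo-2-(methoxymethoxy)benzyl groups at C6 and C8 of ring A, with the chelated 5-OH left free; its partner is the N-hydroxyphthalimide ester of 2-(methoxymethoxy)phenylacetic acid. Acidic removal of the four MOM groups then gives the target.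

Key step: step 5

Remark on labels: rings A and C are the chromanone, ring B is the C2 phenyl, rings D are the two inner benzyl rings (C1 bears the CH2 to ring A, C2 the oxygen, C5 the bond made in step 5), rings E are the two outer benzyl rings.
Assumption: (S)-pinostrobin is used enantiopure, and its 5-OH, hydrogen-bonded to the C4 carbonyl, is not alkylated by MOMCl with an amine base.

Step 1
Reactants: 1 (S)-pinostrobin; 2 5-bromo-2-hydroxybenzyl alcohol (3 equiv, in portions)
Product: 4 (2S)-6,8-bis(5-bromo-2-hydroxybenzyl)-5-hydroxy-7-methoxyflavanone, via ortho-quinone methide 3 (not isolated)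
Conditions: ZnCl2, 1,4-dioxane, 90 °C
Reagents that add atoms: none
Why: In this Friedel–Crafts-type hydroxybenzylation, ZnCl2 dehydrates 2 to the ortho-quinone methide 3, which is attacked in a conjugate sense by the only two free, oxygen-flanked positions of ring A (C6 and C8), while the bromine para to the phenol of 2 blocks its self-condensation and the non-basic medium should leave C2 untouched.

Step 2
Reactants: 4 (2S)-6,8-bis(5-bromo-2-hydroxybenzyl)-5-hydroxy-7-methoxyflavanone
Product: 5 (2S)-6,8-bis[5-bromo-2-(methoxymethoxy)benzyl]-5-hydroxy-7-methoxyflavanone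
Conditions: MOMCl, i-Pr2NEt, CH2Cl2, 0 °C to rt
Reagents that add atoms: chloromethyl methyl ether (MOMCl), COCCl
Why: Williamson-type O-alkylation with a weak, non-nucleophilic amine base should cap only the two ring D phenols, because the 5-OH is locked in its hydrogen bond to C4=O and flanked by the C6 benzyl group, and such a base at low temperature should not open ring C, so C2 is retained.

Step 3
Reactants: 6 2-hydroxyphenylacetic acid
Product: 8 2-[2-(methoxymethoxy)phenyl]acetic acid, via MOM ester 7 (not isolated)
Conditions: MOMCl, i-Pr2NEt, CH2Cl2, 0 °C to rt; then LiOH, THF/H2O, rt; aq. HCl to pH 4, 0 °C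
Reagents that add atoms: chloromethyl methyl ether (MOMCl), COCCl; lithium hydroxide, [Li+].[OH-] (supplies the carboxyl OH oxygen on ester cleavage)
Why: Exhaustive methoxymethylation followed by saponification should cleave only the acyl–oxygen bond of the MOM ester, since the aryl MOM ether is inert to hydroxide, and the capped phenol can no longer lactonise to benzofuran-2(3H)-one when the acid is activated.

Step 4
Reactants: 8 2-[2-(methoxymethoxy)phenyl]acetic acid; 9 N-hydroxyphthalimide
Product: 10 1,3-dioxoisoindolin-2-yl 2-[2-(methoxymethoxy)phenyl]acetate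
Conditions: DIC, DMAP (cat.), CH2Cl2, 0 °C to rt
Reagents that add atoms: none
Why: Steglich-type carbodiimide esterification joins the acid to the acidic N–OH of 9 under neutral conditions that the MOM ether tolerates.

Step 5
Reactants: 5 (2S)-6,8-bis[5-bromo-2-(methoxymethoxy)benzyl]-5-hydroxy-7-methoxyflavanone; 10 1,3-dioxoisoindolin-2-yl 2-[2-(methoxymethoxy)phenyl]acetate (4 equiv, in two portions)
Product: 11 (2S)-5-hydroxy-7-methoxy-6,8-bis{2-(methoxymethoxy)-5-[2-(methoxymethoxy)benzyl]benzyl}flavanone
Conditions: NiBr2(dme) (20 mol%), dtbbpy (20 mol%), AgNO3 (30 mol%), NMP, Mg anode, RVC cathode, undivided cell, constant current, rt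
Reagents that add atoms: none
Why: Cathodic reduction turns the divalent nickel–dtbbpy precatalyst into low-valent nickel, which inserts into the C5–Br bond of each ring D; ester 10 takes up one electron (at the silver-coated cathode or from reduced nickel) and fragments to phthalimide anion, CO2 and the 2-(methoxymethoxy)benzyl radical, which the arylnickel species captures, and reductive elimination from the resulting trivalent nickel forges the aryl–CH2 bond, the cycle then repeating on the second arm. The closest known reaction type is the nickel-catalysed electroreductive decarboxylative arylation of N-hydroxyphthalimide esters with aryl halides, a cross-electrophile coupling, applied here twice in one flask. No ring is closed and no stereocentre is created; C2 should persist because the medium holds no strong base and the working potential stays well above that needed to reduce the hydrogen-bonded aryl ketone. The step needs cross-coupling to outrun benzyl radical dimerisation and hydrodebromination, and bond formation at C5 of ring D only: the bromines fix the sites, low current density with portionwise 10 keeps the radical concentration low, and the MOM ethers prevent phenoxide formation and acyl transfer from 10. Magnesium ions from the anode occupy the 5-hydroxy/C4-carbonyl chelate so that nickel stays on the bipyridine, and the sacrificial anode spares the electron-rich rings from oxidation.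

Step 6
Reactants: 11 (2S)-5-hydroxy-7-methoxy-6,8-bis{2-(methoxymethoxy)-5-[2-(methoxymethoxy)benzyl]benzyl}flavanone
Product: 12 5''-(2''''-hydroxybenzyl)uvarinol, (2S)-5-hydroxy-6,8-bis[2-hydroxy-5-(2-hydroxybenzyl)benzyl]-7-methoxyflavanone
Conditions: HCl, MeOH/THF, 40 °C
Reagents that add atoms: none
Why: Acid-catalysed acetal exchange with methanol should remove all four aryl MOM ethers as dimethoxymethane, which keeps formaldehyde equivalents away from the electron-rich rings, while the 7-OMe ether, the diarylmethane links and the flavanone C2 centre are stable to mild acid.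

Compound list
1 | (S)-pinostrobin, (2S)-5-hydroxy-7-methoxy-2-phenylchroman-4-one | COc1cc(O)c2c(c1)O[C@H](c1ccccc1)CC2=O | starting material
2 | 5-bromo-2-hydroxybenzyl alcohol | OCc1cc(Br)ccc1O | starting material
3 | 4-bromo-6-methylidenecyclohexa-2,4-dien-1-one (ortho-quinone methide) | C=C1C=C(Br)C=CC1=O | intermediate
4 | (2S)-6,8-bis(5-bromo-2-hydroxybenzyl)-5-hydroxy-7-methoxyflavanone | COc1c(Cc2cc(Br)ccc2O)c(O)c2c(c1Cc1cc(Br)ccc1O)O[C@H](c1ccccc1)CC2=O | intermediate
5 | (2S)-6,8-bis[5-bromo-2-(methoxymethoxy)benzyl]-5-hydroxy-7-methoxyflavanone | COc1c(Cc2cc(Br)ccc2OCOC)c(O)c2c(c1Cc1cc(Br)ccc1OCOC)O[C@H](c1ccccc1)CC2=O | intermediate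
6 | 2-hydroxyphenylacetic acid | OC(=O)Cc1ccccc1O | starting material
7 | methoxymethyl 2-[2-(methoxymethoxy)phenyl]acetate | COCOC(=O)Cc1ccccc1OCOC | intermediate
8 | 2-[2-(methoxymethoxy)phenyl]acetic acid | COCOc1ccccc1CC(=O)O | intermediate
9 | N-hydroxyphthalimide | O=C1c2ccccc2C(=O)N1O | starting material
10 | 1,3-dioxoisoindolin-2-yl 2-[2-(methoxymethoxy)phenyl]acetate | COCOc1ccccc1CC(=O)ON1C(=O)c2ccccc2C1=O | intermediate
11 | (2S)-5-hydroxy-7-methoxy-6,8-bis{2-(methoxymethoxy)-5-[2-(methoxymethoxy)benzyl]benzyl}flavanone | COc1c(Cc2cc(Cc3ccccc3OCOC)ccc2OCOC)c(O)c2c(c1Cc1cc(Cc3ccccc3OCOC)ccc1OCOC)O[C@H](c1ccccc1)CC2=O | intermediate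
12 | 5''-(2''''-hydroxybenzyl)uvarinol, (2S)-5-hydroxy-6,8-bis[2-hydroxy-5-(2-hydroxybenzyl)benzyl]-7-methoxyflavanone | COc1c(Cc2cc(Cc3ccccc3O)ccc2O)c(O)c2c(c1Cc1cc(Cc3ccccc3O)ccc1O)O[C@H](c1ccccc1)CC2=O | target

Total step count: 6. Longest linear sequence: 4 steps (1, 2, 5, 6; the branch 3, 4, 5, 6 is equally long).

Steps most likely to fail

Step 5. The benzyl radical may be generated faster than the two electron-rich aryl bromides are engaged, so that radical dimerisation and hydrodebromination take over and the second arm stays uncoupled. The fallback sets out from 5 and comes back at 11 through a twofold Negishi coupling, a two-electron palladium cycle without free radicals. Commercial 2-(methoxymethoxy)benzaldehyde would be reduced (NaBH4, MeOH, 0 °C) to [2-(methoxymethoxy)phenyl]methanol F1. This would be converted (MsCl, Et3N, LiCl, CH2Cl2, 0 °C) into 1-(chloromethyl)-2-(methoxymethoxy)benzene F2, and zinc dust with LiCl in THF would insert to give [2-(methoxymethoxy)benzyl]zinc chloride F3. Slow addition of excess F3 to 5 with Pd(OAc)2 and SPhos in THF at rt should give 11. The first equivalent of F3 is spent on the acidic 5-OH, and the ketone and MOM ethers tolerate the organozinc.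

Step 1. The second C-benzylation may stall and the quinone methide may oligomerise at temperatures mild enough to keep C2 intact, whereas more forcing Lewis-acid treatment may open and reclose ring C and erode the C2 configuration. The fallback sets out from 1 and 2 and comes back at 5 by separating conversion from stereochemical integrity. The benzylation would be driven to completion (ZnCl2, dioxane, reflux, large excess of 2) without regard to C2, giving racemic or scalemic 6,8-bis(5-bromo-2-hydroxybenzyl)-5-hydroxy-7-methoxyflavanone F4. MOM protection as in step 2 would give racemic 6,8-bis[5-bromo-2-(methoxymethoxy)benzyl]-5-hydroxy-7-methoxyflavanone F5, and preparative chiral-phase SFC would deliver the (2S)-enantiomer, which is 5. Cheap racemic pinostrobin can feed this branch equally well.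

Step 2. The amine base may induce opening and reclosure of ring C, which erodes C2, or alkylation of the two hindered ring D phenols may stay incomplete. The fallback sets out from 4 and comes back at 12 with silyl ethers installed under near-neutral conditions. TBSCl and imidazole in DMF at rt should give (2S)-6,8-bis[5-bromo-2-(tert-butyldimethylsilyloxy)benzyl]-5-hydroxy-7-methoxyflavanone F6. The electroreductive coupling with 10 under the conditions of step 5 should then give (2S)-6,8-bis{2-(tert-butyldimethylsilyloxy)-5-[2-(methoxymethoxy)benzyl]benzyl}-5-hydroxy-7-methoxyflavanone F7. HCl in MeOH/THF removes the silyl and MOM groups together to give 12.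

Further compounds
F1 | step 5 | [2-(methoxymethoxy)phenyl]methanol | COCOc1ccccc1CO
F2 | step 5 | 1-(chloromethyl)-2-(methoxymethoxy)benzene | COCOc1ccccc1CCl
F3 | step 5 | [2-(methoxymethoxy)benzyl]zinc chloride | COCOc1ccccc1C[Zn]Cl
F4 | step 1 | racemic 6,8-bis(5-bromo-2-hydroxybenzyl)-5-hydroxy-7-methoxyflavanone | COc1c(Cc2cc(Br)ccc2O)c(O)c2c(c1Cc1cc(Br)ccc1O)OC(c1ccccc1)CC2=O
F5 | step 1 | racemic 6,8-bis[5-bromo-2-(methoxymethoxy)benzyl]-5-hydroxy-7-methoxyflavanone | COc1c(Cc2cc(Br)ccc2OCOC)c(O)c2c(c1Cc1cc(Br)ccc1OCOC)OC(c1ccccc1)CC2=O
F6 | step 2 | (2S)-6,8-bis[5-bromo-2-(tert-butyldimethylsilyloxy)benzyl]-5-hydroxy-7-methoxyflavanone | COc1c(Cc2cc(Br)ccc2O[Si](C)(C)C(C)(C)C)c(O)c2c(c1Cc1cc(Br)ccc1O[Si](C)(C)C(C)(C)C)O[C@H](c1ccccc1)CC2=O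
F7 | step 2 | (2S)-6,8-bis{2-(tert-butyldimethylsilyloxy)-5-[2-(methoxymethoxy)benzyl]benzyl}-5-hydroxy-7-methoxyflavanone | COc1c(Cc2cc(Cc3ccccc3OCOC)ccc2O[Si](C)(C)C(C)(C)C)c(O)c2c(c1Cc1cc(Cc3ccccc3OCOC)ccc1O[Si](C)(C)C(C)(C)C)O[C@H](c1ccccc1)CC2=O
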